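**Retrosynthetic overview**
1. Rings A, B, C and D and seven of the eight stereocentres (C3, C4, C5, C6, C8, C9, C13) come intact from gibberellin A four (1); no carbocycle is built and only C10 is re-made.
2. Masking and activation: 1 → methyl ester 2 → triethylsilyl ether 3 → thionolactone 4 (C19=O to C19=S), which makes the tertiary C10–O bond radical-labile.
3. Key disconnection C10–C20: C20 is carbon monoxide (5), inserted under light into the C10–O bond of 4. The lactone ring opens and the only new ring, the six-membered 19,20-thioanhydride of 6, closes on the α face where C19 sits.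
4. Last disconnection, the two C–S bonds of 6: one-pot oxidative hydrolysis, saponification and desilylation (through 7 and 8) give gibberellin A thirteen (9).

Assumption: gibberellin A four (CAS 468-44-0), the fermentation-derived plant-growth regulator sold in technical grade, is taken as the commercial starting material.

**Step 1**
Reactants: 1 gibberellin A four
Product: 2 gibberellin A four methyl ester
Conditions: MeI, KHCO3, DMF, 23 °C
Reagents that add atoms: iodomethane, CI
Why: SN2 O-alkylation of the C7 carboxylate under bicarbonate masks the acid under conditions too mild to open the lactone or epimerise C3 by retro-aldol, so no stereocentre is touched.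

**Step 2**
Reactants: 2 gibberellin A four methyl ester
Product: 3 3-O-triethylsilyl gibberellin A four methyl ester
Conditions: Et3SiOTf, 2,6-lutidine, CH2Cl2, −40 to 0 °C
Reagents that add atoms: triethylsilyl trifluoromethanesulfonate, CC[Si](CC)(CC)OS(=O)(=O)C(F)(F)F
Why: Silyl triflate silylation caps the hindered axial 3β-hydroxyl, the only O–H left that would react with the thionating agent, without touching a stereocentre.

**Step 3**
Reactants: 3 3-O-triethylsilyl gibberellin A four methyl ester
Product: 4 3-O-triethylsilyl gibberellin A four methyl ester 19-thionolactone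
Conditions: Lawesson's reagent (0.7 equiv), pyridine (0.2 equiv), toluene, 100 °C
Reagents that add atoms: Lawesson's reagent, COc1ccc(cc1)P1(=S)SP(=S)(S1)c1ccc(OC)cc1
Why: Lawesson thionation (O/S exchange through a Wittig-like thiaoxaphosphetane) should be faster at the strained, E-configured bicyclic lactone carbonyl than at the hindered acyclic C7 ester, leaves silyl ether and alkene alone, and turns the C10–O bond into a radical-labile O-alkyl thionoester without touching a stereocentre.

**Step 4**
Reactants: 4 3-O-triethylsilyl gibberellin A four methyl ester 19-thionolactone; 5 carbon monoxide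
Product: 6 3-O-triethylsilyl gibberellin A thirteen 7-methyl ester 19,20-thioanhydride
Conditions: CO (80 atm), t-BuN=Nt-Bu (0.2 equiv), hν (365 nm), PhCF3 (3 mM), 0 °C, sapphire-window autoclave
Reagents that add atoms: carbon monoxide, [C-]#[O+]
Why: Proposed new method: a photo-initiated tert-butyl-radical chain that carbonylatively ring-expands a thionolactone to a cyclic thioanhydride, in which t-Bu• (from photolysis of the azoalkane) adds to the C=S sulfur of 4, the adduct radical undergoes β-scission of the tertiary C10–O bond (as in Barton–McCombie fragmentation and radical ring-opening of thionolactones) to give a C10 radical tethered to a C19 S-tert-butyl thioester, CO is captured reversibly, and only the acyl radical on the α face can reach sulfur and close by intramolecular homolytic substitution with loss of the chain-carrying t-Bu• (closest known reaction type: radical carbonylation followed by acyl-radical cyclisation onto a tert-butyl sulfide sulfur to give thiolactones), so the C10 quaternary centre is set in the natural configuration by the 1,3-diaxial C19 tether while the β-acyl radical reverts by decarbonylation.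

**Step 5**
Reactants: 6 3-O-triethylsilyl gibberellin A thirteen 7-methyl ester 19,20-thioanhydride
Product: 9 gibberellin A thirteen, via diacid methyl ester 7 (not isolated), via silyl ether triacid 8 (not isolated)
Conditions: LiOH, H2O2, THF/H2O, 0 °C; then Na2SO3; then MeOH, 65 °C; then 1 M HCl, THF, 23 °C
Reagents that add atoms: hydrogen peroxide, OO; lithium hydroxide, [Li+].[OH-]; water, O
Why: Hydroperoxide-mediated oxidative hydrolysis of the thioanhydride (as for thioesters) frees both acids and removes sulfur as sulfate, sulfite destroys the excess peroxide before warming so that the 16-ene is not epoxidised, the remaining hydroxide then saponifies the C7 methyl ester (BAc2) and dilute acid cleaves the silyl ether, and because C19 is a carboxylate from the first operation on, C3 cannot epimerise by retro-aldol and no stereocentre is touched.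

**Compound list**
1 | gibberellin A four (CAS 468-44-0; ent-3α,10β-dihydroxy-20-norgibberell-16-ene-7,19-dioic acid 19,10-lactone; as drawn: 3β-OH, C19 on C4α lactonised to the oxygen on C10α, 7-CO2H on C6, 16(17)-exo-methylene) | C=C1C[C@]23C[C@H]1CC[C@H]2[C@]1(O4)CC[C@H](O)[C@@](C)(C4=O)[C@H]1[C@@H]3C(=O)O | starting material
2 | gibberellin A four methyl ester (7-CO2Me, otherwise as 1) | C=C1C[C@]23C[C@H]1CC[C@H]2[C@]1(O4)CC[C@H](O)[C@@](C)(C4=O)[C@H]1[C@@H]3C(=O)OC | intermediate
3 | 3-O-triethylsilyl gibberellin A four methyl ester (3β-OSiEt3) | C=C1C[C@]23C[C@H]1CC[C@H]2[C@]1(O4)CC[C@H](O[Si](CC)(CC)CC)[C@@](C)(C4=O)[C@H]1[C@@H]3C(=O)OC | intermediate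
4 | 3-O-triethylsilyl gibberellin A four methyl ester 19-thionolactone (lactone C19=O replaced by C19=S; ring oxygen still on C10α) | C=C1C[C@]23C[C@H]1CC[C@H]2[C@]1(O4)CC[C@H](O[Si](CC)(CC)CC)[C@@](C)(C4=S)[C@H]1[C@@H]3C(=O)OC | intermediate
5 | carbon monoxide | [C-]#[O+] | starting material
6 | 3-O-triethylsilyl gibberellin A thirteen 7-methyl ester 19,20-thioanhydride (six-membered C19(=O)–S–C20(=O) ring bridging C4α and C10α) | C=C1C[C@]23C[C@H]1CC[C@H]2[C@]1(C(=O)S4)CC[C@H](O[Si](CC)(CC)CC)[C@@](C)(C4=O)[C@H]1[C@@H]3C(=O)OC | intermediate
7 | 3-O-triethylsilyl gibberellin A thirteen 7-methyl ester (free 19- and 20-acids, both α) | C=C1C[C@]23C[C@H]1CC[C@H]2[C@]1(C(=O)O)CC[C@H](O[Si](CC)(CC)CC)[C@@](C)(C(=O)O)[C@H]1[C@@H]3C(=O)OC | intermediate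
8 | 3-O-triethylsilyl gibberellin A thirteen (triacid) | C=C1C[C@]23C[C@H]1CC[C@H]2[C@]1(C(=O)O)CC[C@H](O[Si](CC)(CC)CC)[C@@](C)(C(=O)O)[C@H]1[C@@H]3C(=O)O | intermediate
9 | gibberellin A thirteen (ent-3α-hydroxygibberell-16-ene-7,19,20-trioic acid; as drawn: 3β-OH, 7-, 19- and 20-carboxylic acids, 16(17)-exo-methylene) | C=C1C[C@]23C[C@H]1CC[C@H]2[C@]1(C(=O)O)CC[C@H](O)[C@@](C)(C(=O)O)[C@H]1[C@@H]3C(=O)O | target

**Totals**
Total steps: 5. Longest linear sequence: 5 steps (1 → 9).

**Steps most likely to fail**

Step 4 (the proposed new step). Risks:
- The C10 radical may attack sulfur directly and give the 19,10-thiolactone (thiono-to-thiolo rearrangement).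
- Radicals may add to a second thionolactone.
- Chains may be short.
- The weakly absorbing thiocarbonyl may be excited directly.

High CO pressure, low temperature and high dilution are chosen against these.

Step 3. Risks: slow thionation at the hindered bridged carbonyl, competing attack at the C7 ester, and acid-catalysed thiono-to-thiolo rearrangement.

Fallback, setting out from 3: the carbonyl oxygen is activated by alkylation instead of direct O/S exchange. Me3OBF4 with 2,6-di-tert-butylpyridine in CH2Cl2 at 0 °C gives O-methyl lactonium tetrafluoroborate F1, which is treated at −40 °C with anhydrous NaSH in MeCN/pyridine. Loss of methanol from the tetrahedral adduct comes back to the route at 4.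

Step 5. Risks: sluggish saponification of the hindered C7 methyl ester and peroxide side reactions.

Fallback, setting out from 6: thiophilic hydrolysis with AgNO3 and 2,6-lutidine in THF/H2O gives 7, this time isolated. HF·pyridine in THF then gives gibberellin A thirteen 7-methyl ester F2. n-PrSLi in HMPA at 23 °C cleaves the methyl ester by SN2 attack at the methyl carbon and comes back to the route at 9.

**Further compounds**
F1 | step 3 | O-methyl lactonium tetrafluoroborate (C19 carbonyl oxygen of 3 methylated) | C=C1C[C@]23C[C@H]1CC[C@H]2[C@]1(O4)CC[C@H](O[Si](CC)(CC)CC)[C@@](C)(C4=[O+]C)[C@H]1[C@@H]3C(=O)OC.F[B-](F)(F)F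
F2 | step 5 | gibberellin A thirteen 7-methyl ester | C=C1C[C@]23C[C@H]1CC[C@H]2[C@]1(C(=O)O)CC[C@H](O)[C@@](C)(C(=O)O)[C@H]1[C@@H]3C(=O)OC
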